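(The data were computed for an exercise; scatter was added.)

The questions below come down to one: how much target stands at 80 min, and does the way of charging move it by more than the margin?

the same everywhere: solid reagent 0.625 M; catalyst 1.2 mM

| flask | starting material | second substrate | remark | time |
|---|---|---|---|---|
| south | 0.25 M | 0.125 M | run made earlier |  |
| north-west | 0.25 M | 0.062 M | run made earlier |  |
| south-east | 0.25 M | 0.25 M | run made earlier |  |
| violet | 0.25 M (in portions, 3, over 30 min) | 0.125 M | first portion at the start, last at 30 min | 80 min |
| teal | 0.25 M | 0.125 M (fed, over 30 min) | all else is in the flask from the start; the feed brings no volume worth counting | 80 min |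
| ochre | 0.25 M (fed, over 30 min) | 0.125 M | all else is in the flask from the start; the feed brings no volume worth counting | 80 min |
| amber | 0.25 M | 0.125 M | everything together at the start | 80 min |

| run | time / min | target / % |
|---|---|---|
| south | 12.0 | 2.2 |
| south | 25.0 | 5.2 |
| south | 30.0 | 6.7 |
| south | 50.0 | 13.7 |
| south | 60.0 | 17.1 |
| south | 80.0 | 25.0 |
| north-west | 8.00 | 0.7 |
| north-west | 12.0 | 2.3 |
| north-west | 20.0 | 4.2 |
| north-west | 25.0 | 4.3 |
| north-west | 40.0 | 10.6 |
| north-west | 60.0 | 18.0 |
| north-west | 90.0 | 28.2 |
| south-east | 5.00 | 0.4 |
| south-east | 15.0 | 1.7 |
| south-east | 25.0 | 4.5 |
| south-east | 40.0 | 10.7 |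
| south-east | 60.0 | 18.3 |
| south-east | 80.0 | 24.3 |
| south-east | 90.0 | 28.4 |

(scatter of a reading: 0.5 percentage points)

* the flask that comes out highest in amount of target, in percent of the starting material charged, or "all alike" when all lie within 1.5 percentage points (violet / teal / ochre / amber / all alike)
* target at the end, in percent of the starting material charged, violet
* target at the end, in percent of the starting material charged, teal
* target at the end, in percent of the starting material charged, ochre
* target at the end, in percent of the starting material charged, amber

- as a solid, counted per litre of solution: solid reagent
- at the start none of the solid reagent is in solution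
- a reading or a percentage of target counts all its forms, free or not

I built the flask up one process at a time. First I took the main step by itself, starting material going to target at a steady pace, and averaged the north-west and south-east runs between 40.0 min and 90.0 min. That gave r = 8.82 × 10⁻⁴ M min⁻¹, the target made per minute on the straight part of the curve. A ramp at r starting from zero gives 28.2% of the charge at 80 min.

Then I added the slow start. Carrying the line back from 40.0 min put its foot at a dead time L = 9.83 min, which lowered the number to 24.8%.

Last came the charging. The north-west and south-east runs, with 0.062 M and 0.25 M of second substrate, read 18.0% and 18.3% at 60.0 min, a gap smaller than the scatter, so I took nothing off for teal's feed. Ochre's feed brings starting material at 9.44 times r. By 30 min the line has used 0.0178 M, less than violet's single portion of 0.0833 M. So I took amber as the zero of the scale, added nothing for the feeds, and reckoned 24.8% for each flask.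

The forecast said all alike, with 24.6% for violet, 24.8% for teal, 24.2% for ochre and 24.8% for amber, setting ochre a little under my number. Its ground was “The clock is therefore set by the solid and catalyst”.

The flasks gave 24.2% for violet, 24.7% for teal, 24.3% for ochre and 24.7% for amber: all alike, as forecast.

    second substrate ⇌ dormant form (K = 4.40, k = 0.0710 min⁻¹)
    second substrate + partner + catalyst → catalyst + second product (k = 13.0 M⁻² min⁻¹)
    starting material + partner + catalyst → catalyst + target (k = 180 M⁻² min⁻¹)
    catalyst + target ⇌ idle complex (K = 11.0 M⁻¹, k = 0.180 M⁻¹ min⁻¹)
    solid reagent ⇌ partner, rate k5*(cs5 - [partner]) while solid is left; crystals form when [partner] > cs5 (solubility = 0.130 M, k = 0.0100 min⁻¹)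

The way of charging moved the flasks by less than the margin. In amber, with the low solubility of partner taken away, target reached 97.4% instead of 24.7%, so the dissolving of solid reagent is the rate-limiting step there. The partner reaches the solution from the solid reagent at no more than 0.00130 M min⁻¹, above r. Read at 3.0 h, amber on r and L gives 60.1%. The computed flask held 52.5%, lower, so the ramp bends beyond the window it was read in.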